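(The earlier runs and the new flask were generated by integration with made-up constants; the scatter is artificial.)

You cannot put more than 60.0% of Wednesday's substrate onto the first nucleophile, since that is what its charge comes to as a fraction of the substrate charge. In Thursday's flask, with less substrate, the same charge comes to 92.3%. Wednesday's flask is the one asked about.

| flask | substrate | first nucleophile | second nucleophile | remark | time |
|---|---|---|---|---|---|
| Wednesday's | 0.020 M | 0.012 M | 0.036 M | the very flask that is asked about, followed so far |  |
| Thursday's | 0.013 M | 0.012 M | 0.036 M | run made earlier |  |
| flask | 0.020 M | 0.0120 M | 0.0360 M |  | 5.0 h |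

Wednesday's run (percent of the substrate charged)

| time / min | target / % | other capture product / % |
|---|---|---|
| 10.0 | 42.6 | 41.5 |
| 15.0 | 43.7 | 44.4 |
| 25.0 | 43.8 | 45.9 |
| 40.0 | 44.1 | 46.3 |
| 80.0 | 44.6 | 45.6 |
| 120 | 43.7 | 46.1 |

Thursday's run (percent of the substrate charged)

| time / h | target / % | other capture product / % |
|---|---|---|
| 0.667 | 50.8 | 36.8 |
| 1.33 | 51.1 | 37.1 |
| 2.00 | 51.0 | 37.0 |
| 2.50 | 51.2 | 37.5 |
| 3.00 | 51.1 | 37.4 |
| 4.00 | 51.1 | 37.2 |

(scatter of a reading: 0.3 percentage points)

- ratio of target to other capture product at 8.0 s
- ratio of target to other capture product at 6.0 min
- ratio of target to other capture product at 5.0 h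

- candidate steps: substrate -> intermediate; first nucleophile + intermediate -> target; second nucleophile + intermediate -> other capture product; target <-> isomer of the product

Both runs have gone flat, and you can take what the other capture product leaves as the share of the substrate that the first nucleophile took: 53.9% on Wednesday and 62.8% on Thursday. Target makes up 0.811 of that share on Wednesday and 0.814 on Thursday, and the isomer of the product is the rest.

Suppose the two nucleophiles compete for one intermediate, each in proportion to what is left of it. Then the logarithm of the fraction of first nucleophile left, over that of the second, stays constant. Call this the selectivity factor; Thursday's last readings give 7.91.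

Both flasks have the same nucleophile charges, so capture starts in both at the factor times the charge ratio, 2.64. Wednesday's extra substrate carries its flask further along the same curve. Its last reading puts its second nucleophile at 74.4%, and raising that to the factor gives 9.64% of the first left, against 10.2% by subtraction from the same reading. Wednesday's last capture therefore divides between first and second nucleophile at a reckoned ratio of 0.360, lower than Thursday's 0.973.

My own reckoning puts 8.0 s just below the starting 2.64, and 5.0 h at 0.951, which is Thursday's proportion of target applied to Wednesday's last reading. For 6.0 min I say no more than that it lies between them.

The forecast gives 2.5, 1.2 and 0.958, the last slightly above my end figure, and adds of the first, “so this could fall toward 2.1”.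

The flask gives 2.54, 1.18 and 0.960.

    substrate → intermediate (k = 0.00480 /s)
    first nucleophile + intermediate → target (k = 19.0 /M/s)
    second nucleophile + intermediate → other capture product (k = 2.40 /M/s)
    target ⇌ isomer of the product (K = 0.230, k = 0.00950 /s)

Now cut the second nucleophile to 0.022 M and hold the rest of the recipe. That neighbouring flask ends with 62.3% of its second nucleophile, and raising this to the factor gives 2.37% of the first left, where the neighbour shows 2.37%. The first nucleophile's share is then 58.6% of the substrate, and the other capture product's is 41.4%. Taking Thursday's proportion of target in the first share gives a ratio of 1.15, and the neighbour's ratio at 5.0 h is 1.15.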